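**Plan**

- Ring A is a 4-acylresorcinol carrying the geranyl group on O4' only. This is the oxidation pattern of a 6-acyl-3-alkoxycyclohex-2-en-1-one (C1=O becomes 2'-OH, the C3 enol-ether oxygen becomes the 4'-O-geranyl ether, C6 becomes C1'), so the two ring A oxygens are different from the first step on.
- Retrosynthetic cuts, in order: the two O–Si bonds; the C5=C6 unsaturation of ring A (back to the cyclohexenone); the C1'–C(=O) bond; the O–CH2 bond of the geranyl ether.
- Forward: geraniol goes onto the dione oxygen (step 1), the hydroxy acid is silylated and activated (steps 2–3), the C6 enolate is C-acylated (step 4), ring A is aromatised by selenoxide elimination (steps 5–6), and the silyl groups come off (step 7). No ring is built; ring A comes from cyclohexane-1,3-dione and ring B from the hydroxy acid.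
- The single stereocenter, (R) at the carbinol carbon, comes from (R)-3-(4-hydroxyphenyl)lactic acid; no bond to it is made or broken. The 2E alkene comes from geraniol.
- Compounds 3 and 8 to 14 contain an allyl vinyl ether, so every step runs at or below room temperature to keep a Claisen rearrangement from setting in.

Key step: step 4

Assumption: (R)-3-(4-hydroxyphenyl)lactic acid is bought as the single enantiomer; because the priority order O > C=O > CH2 > H holds at its C2 in every intermediate, the descriptor stays (R) up to the target.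

**Route**

Step 1
Reactants: 1 cyclohexane-1,3-dione; 2 geraniol
Product: 3 3-(geranyloxy)cyclohex-2-en-1-one
Conditions: PPh3, DIAD, THF, 0 °C → rt
Reagents that add atoms: none
Why: Mitsunobu reaction in which the acidic enol of the 1,3-dione is the pronucleophile and should displace the geranyl oxyphosphonium ion at its primary carbon through oxygen, giving the vinylogous ester without any acid that would ionise geraniol and without touching the 2E alkene.

Step 2
Reactants: 4 (R)-3-(4-hydroxyphenyl)lactic acid
Product: 6 (2R)-2-(tert-butyldimethylsilyloxy)-3-[4-(tert-butyldimethylsilyloxy)phenyl]propanoic acid, via tris-silyl ester 5 (not isolated)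
Conditions: TBSCl (3.5 equiv), imidazole, DMF, rt; then crude 5 in AcOH/THF/H2O (3:1:1), rt
Reagents that add atoms: tert-butyldimethylsilyl chloride, CC(C)(C)[Si](C)(C)Cl
Why: Exhaustive silylation with TBSCl and imidazole followed by selective hydrolysis of the silyl ester, which is far more labile than the aryl and secondary silyl ethers, should give the bis-silylated acid with the stereocenter untouched.

Step 3
Reactants: 6 (2R)-2-(tert-butyldimethylsilyloxy)-3-[4-(tert-butyldimethylsilyloxy)phenyl]propanoic acid
Product: 7 1-[(2R)-2-(tert-butyldimethylsilyloxy)-3-[4-(tert-butyldimethylsilyloxy)phenyl]propanoyl]-1H-benzotriazole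
Conditions: 1H-benzotriazole, DCC, CH2Cl2, 0 °C → rt
Reagents that add atoms: 1H-benzotriazole, c1ccc2[nH]nnc2c1
Why: Carbodiimide activation of the acid and capture of the O-acylisourea by benzotriazole gives the N-acylbenzotriazole under neutral conditions, and an α-oxygenated acid has no azlactone pathway through which the stereocenter could be lost.

Step 4
Reactants: 3 3-(geranyloxy)cyclohex-2-en-1-one; 7 1-[(2R)-2-(tert-butyldimethylsilyloxy)-3-[4-(tert-butyldimethylsilyloxy)phenyl]propanoyl]-1H-benzotriazole
Product: 10 6-[(2R)-2-(tert-butyldimethylsilyloxy)-3-[4-(tert-butyldimethylsilyloxy)phenyl]propanoyl]-3-(geranyloxy)cyclohex-2-en-1-one, via lithium dienolate 8 (not isolated), via lithium diketonate 9 (not isolated)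
Conditions: LiN(iPr)2 (2.2 equiv), 3 (2.2 equiv), THF, −78 °C; then 7 (1.0 equiv) added to the enolate, −78 → −40 °C; aq. NH4Cl
Reagents that add atoms: none
Why: LiN(iPr)2 removes the C6 (α') proton of 3 under kinetic control to give the cross-conjugated dienolate 8, whose C6 adds to the carbonyl of 7, and collapse of the tetrahedral intermediate expels benzotriazolide in a crossed Claisen condensation. The closest known reaction types are the C-acylation of ketone lithium enolates with N-acylbenzotriazoles and the α'-acylation of 3-alkoxycyclohex-2-enones with activated acyl donors. No ring closes and no stereocenter of consequence is created, since C6 of 10 is enolised and later becomes an aromatic carbon. The step needs α' rather than γ (C4) deprotonation, which the amide base at −78 °C secures, and C- rather than O-acylation, which the lithium counter-ion in THF and the soft acylbenzotriazole donor favour. The second equivalent of 8 should convert 10 at once into the chelated diketonate 9, which blocks over-addition and keeps base away from the proton on the silyloxy carbon, so the (R) centre is carried through; the 3 that is protonated back is recovered, and the aqueous NH4Cl quench releases the neutral β-diketone 10 for isolation.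

Step 5
Reactants: 10 6-[(2R)-2-(tert-butyldimethylsilyloxy)-3-[4-(tert-butyldimethylsilyloxy)phenyl]propanoyl]-3-(geranyloxy)cyclohex-2-en-1-one
Product: 12 6-[(2R)-2-(tert-butyldimethylsilyloxy)-3-[4-(tert-butyldimethylsilyloxy)phenyl]propanoyl]-3-(geranyloxy)-6-(phenylselanyl)cyclohex-2-en-1-one, via sodium diketonate 11 (not isolated)
Conditions: NaH (1.05 equiv), THF, 0 °C; then PhSeBr (1.0 equiv, slow addition), −78 °C; aq. NH4Cl
Reagents that add atoms: phenylselenyl bromide, Br[Se]c1ccccc1
Why: Reich α-selenenylation of a β-dicarbonyl compound through its sodium enolate, in which NaH deprotonates the acidic β-diketone 10 irreversibly and the diketonate carbon C6 of 11 should capture PhSeBr at −78 °C faster than the geranyl alkenes can, provided the bromide is never in excess; the new quaternary centre is of no consequence.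

Step 6
Reactants: 12 6-[(2R)-2-(tert-butyldimethylsilyloxy)-3-[4-(tert-butyldimethylsilyloxy)phenyl]propanoyl]-3-(geranyloxy)-6-(phenylselanyl)cyclohex-2-en-1-one
Product: 15 (2R)-2-(tert-butyldimethylsilyloxy)-3-[4-(tert-butyldimethylsilyloxy)phenyl]-1-[4-(geranyloxy)-2-hydroxyphenyl]propan-1-one, via selenoxide 13 (not isolated), via cyclohexadienone 14 (not isolated)
Conditions: NaIO4 (3 equiv), NaHCO3, THF/MeOH/H2O, 0 °C → rt
Reagents that add atoms: none
Why: Selenide oxidation and syn-selenoxide elimination, in which only C5 carries a β-hydrogen so the C5=C6 double bond should form regioselectively below room temperature, after which the 4H-cyclohexa-2,5-dienone 14 is the keto tautomer of a phenol and aromatises by enolisation; periodate does not epoxidise the geranyl alkenes and its excess takes the benzeneselenenic acid on to the seleninic acid before it can add to them.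

Step 7
Reactants: 15 (2R)-2-(tert-butyldimethylsilyloxy)-3-[4-(tert-butyldimethylsilyloxy)phenyl]-1-[4-(geranyloxy)-2-hydroxyphenyl]propan-1-one
Product: 16 (2R)-1-[4-(geranyloxy)-2-hydroxyphenyl]-2-hydroxy-3-(4-hydroxyphenyl)propan-1-one (CNP0159413.1)
Conditions: HF·pyridine, pyridine, THF, 0 °C → rt
Reagents that add atoms: none
Why: Fluoride-driven desilylation with pyridine-buffered HF·pyridine should cleave both the aryl and the secondary silyl ether without a basic medium that could epimerise the α-ketol through its enediol and without an acid strong enough to ionise the geranyl ether.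

**Compound list**

1 | cyclohexane-1,3-dione | O=C1CCCC(=O)C1 | starting material
2 | geraniol, (2E)-3,7-dimethylocta-2,6-dien-1-ol | CC(C)=CCC/C(C)=C/CO | starting material
3 | 3-(geranyloxy)cyclohex-2-en-1-one | CC(C)=CCC/C(C)=C/COC1=CC(=O)CCC1 | intermediate
4 | (R)-3-(4-hydroxyphenyl)lactic acid | O=C(O)[C@H](O)Cc1ccc(O)cc1 | starting material
5 | tert-butyldimethylsilyl (2R)-2-(tert-butyldimethylsilyloxy)-3-[4-(tert-butyldimethylsilyloxy)phenyl]propanoate (formed in the flask) | O=C(O[Si](C)(C)C(C)(C)C)[C@H](O[Si](C)(C)C(C)(C)C)Cc1ccc(O[Si](C)(C)C(C)(C)C)cc1 | intermediate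
6 | (2R)-2-(tert-butyldimethylsilyloxy)-3-[4-(tert-butyldimethylsilyloxy)phenyl]propanoic acid | O=C(O)[C@H](O[Si](C)(C)C(C)(C)C)Cc1ccc(O[Si](C)(C)C(C)(C)C)cc1 | intermediate
7 | 1-[(2R)-2-(tert-butyldimethylsilyloxy)-3-[4-(tert-butyldimethylsilyloxy)phenyl]propanoyl]-1H-benzotriazole | O=C([C@H](O[Si](C)(C)C(C)(C)C)Cc1ccc(O[Si](C)(C)C(C)(C)C)cc1)n1nnc2ccccc21 | intermediate
8 | lithium C6 dienolate of 3, lithium 3-(geranyloxy)cyclohexa-1,3-dien-1-olate numbered from the oxido carbon (formed in the flask) | CC(C)=CCC/C(C)=C/COC1=CC(O[Li])=CCC1 | intermediate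
9 | lithium diketonate of 10, deprotonated at C6 (formed in the flask) | CC(C)=CCC/C(C)=C/COC1=CC(O[Li])=C(C(=O)[C@H](O[Si](C)(C)C(C)(C)C)Cc2ccc(O[Si](C)(C)C(C)(C)C)cc2)CC1 | intermediate
10 | 6-[(2R)-2-(tert-butyldimethylsilyloxy)-3-[4-(tert-butyldimethylsilyloxy)phenyl]propanoyl]-3-(geranyloxy)cyclohex-2-en-1-one (keto and enol forms, C6 not defined) | CC(C)=CCC/C(C)=C/COC1=CC(=O)C(C(=O)[C@H](O[Si](C)(C)C(C)(C)C)Cc2ccc(O[Si](C)(C)C(C)(C)C)cc2)CC1 | intermediate
11 | sodium diketonate of 10, deprotonated at C6 (formed in the flask) | CC(C)=CCC/C(C)=C/COC1=CC(O[Na])=C(C(=O)[C@H](O[Si](C)(C)C(C)(C)C)Cc2ccc(O[Si](C)(C)C(C)(C)C)cc2)CC1 | intermediate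
12 | 6-(phenylselanyl) derivative of 10 (both C6 epimers) | CC(C)=CCC/C(C)=C/COC1=CC(=O)C([Se]c2ccccc2)(C(=O)[C@H](O[Si](C)(C)C(C)(C)C)Cc2ccc(O[Si](C)(C)C(C)(C)C)cc2)CC1 | intermediate
13 | selenoxide of 12 (formed in the flask) | CC(C)=CCC/C(C)=C/COC1=CC(=O)C([Se](=O)c2ccccc2)(C(=O)[C@H](O[Si](C)(C)C(C)(C)C)Cc2ccc(O[Si](C)(C)C(C)(C)C)cc2)CC1 | intermediate
14 | cross-conjugated cyclohexa-2,5-dien-1-one with C4H2, keto tautomer of 15 (formed in the flask) | CC(C)=CCC/C(C)=C/COC1=CC(=O)C(C(=O)[C@H](O[Si](C)(C)C(C)(C)C)Cc2ccc(O[Si](C)(C)C(C)(C)C)cc2)=CC1 | intermediate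
15 | (2R)-2-(tert-butyldimethylsilyloxy)-3-[4-(tert-butyldimethylsilyloxy)phenyl]-1-[4-(geranyloxy)-2-hydroxyphenyl]propan-1-one | CC(C)=CCC/C(C)=C/COc1ccc(C(=O)[C@H](O[Si](C)(C)C(C)(C)C)Cc2ccc(O[Si](C)(C)C(C)(C)C)cc2)c(O)c1 | intermediate
16 | (2R)-1-[4-(geranyloxy)-2-hydroxyphenyl]-2-hydroxy-3-(4-hydroxyphenyl)propan-1-one | CC(C)=CCC/C(C)=C/COc1ccc(C(=O)[C@H](O)Cc2ccc(O)cc2)c(O)c1 | target

**Step count**

Total: 7 steps. Longest linear sequence: 6 steps (4 → 16, steps 2 to 7).

**Steps most likely to fail, with fallbacks**

Step 4. The dienolate may be acylated on oxygen, or it may act as a base toward the acyl donor (enolisation instead of addition, with erosion of configuration at the silyloxy carbon). The fallback makes the same C6–C(carbonyl) bond at the aldehyde oxidation level and sets out from acid 6. Coupling of 6 with N,O-dimethylhydroxylamine hydrochloride (EDC·HCl, N-methylmorpholine, CH2Cl2) would give the Weinreb amide F1. Reduction with iBu2AlH in THF at −78 °C would give (2R)-2-(tert-butyldimethylsilyloxy)-3-[4-(tert-butyldimethylsilyloxy)phenyl]propanal F2, used crude. Aldol addition of dienolate 8 (from 3 and LiN(iPr)2, THF, −78 °C) to F2 would give the β-hydroxy ketone F3 as a diastereomer mixture at the two new centres. Both centres disappear on oxidation with Dess–Martin periodinane (NaHCO3, CH2Cl2), where the sequence comes back to the route at 10.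

Step 5. Electrophilic selenium may add to the trisubstituted alkenes of the geranyl chain during selenenylation, and selenenic acid may add to them in step 6. The fallback replaces selenium by sulfur and sets out from 10. Deprotonation with NaH in THF to the sodium diketonate 11 and sulfenylation with S-phenyl benzenethiosulfonate, a reagent that does not add to alkenes, would give the 6-(phenylsulfanyl) diketone F4. NaIO4 in aqueous methanol would give the sulfoxide F5. Gentle warming in toluene (about 50–60 °C, CaCO3) should bring about syn-elimination of benzenesulfenic acid and tautomerisation through 14. This temperature is still well below that of a Claisen rearrangement. The sequence comes back to the route at 15.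

Step 1. The ambident dione may be alkylated at C2 instead of at oxygen, or the displacement may occur with allylic transposition at the tertiary terminus of the geranyl unit. The fallback forms the enol-ether C3–O bond by addition–elimination instead and sets out from 1. Oxalyl chloride with catalytic DMF in CH2Cl2 would give 3-chlorocyclohex-2-en-1-one F6. Geraniol 2, deprotonated with NaH in THF at 0 °C, would then add to C3 of F6 and expel chloride, so the geranyl C–O bond is never ionised. The sequence comes back to the route at 3.

**Further compounds**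

F1 | step 4 | (2R)-2-(tert-butyldimethylsilyloxy)-3-[4-(tert-butyldimethylsilyloxy)phenyl]-N-methoxy-N-methylpropanamide | CON(C)C(=O)[C@H](O[Si](C)(C)C(C)(C)C)Cc1ccc(O[Si](C)(C)C(C)(C)C)cc1
F2 | step 4 | (2R)-2-(tert-butyldimethylsilyloxy)-3-[4-(tert-butyldimethylsilyloxy)phenyl]propanal | O=C[C@H](O[Si](C)(C)C(C)(C)C)Cc1ccc(O[Si](C)(C)C(C)(C)C)cc1
F3 | step 4 | 6-[(2R)-2-(tert-butyldimethylsilyloxy)-3-[4-(tert-butyldimethylsilyloxy)phenyl]-1-hydroxypropyl]-3-(geranyloxy)cyclohex-2-en-1-one | CC(C)=CCC/C(C)=C/COC1=CC(=O)C(C(O)[C@H](O[Si](C)(C)C(C)(C)C)Cc2ccc(O[Si](C)(C)C(C)(C)C)cc2)CC1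
F4 | step 5 | 6-(phenylsulfanyl) derivative of 10 | CC(C)=CCC/C(C)=C/COC1=CC(=O)C(Sc2ccccc2)(C(=O)[C@H](O[Si](C)(C)C(C)(C)C)Cc2ccc(O[Si](C)(C)C(C)(C)C)cc2)CC1
F5 | step 5 | 6-(phenylsulfinyl) derivative of 10 | CC(C)=CCC/C(C)=C/COC1=CC(=O)C(S(=O)c2ccccc2)(C(=O)[C@H](O[Si](C)(C)C(C)(C)C)Cc2ccc(O[Si](C)(C)C(C)(C)C)cc2)CC1
F6 | step 1 | 3-chlorocyclohex-2-en-1-one | O=C1C=C(Cl)CCC1
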